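**Feed the partner.** You suspect the cold recipes for the most cross product, and here is why I look at blue instead.

| setting | south | east | south-west | west | teal | blue | violet | grey | red |
|---|---|---|---|---|---|---|---|---|---|
| starting material | 20 mM | 10 mM | 15 mM | 20 mM | 20 mM | 20 mM | 20 mM | 20 mM | 20 mM |
| partner | 3 equiv | 3 equiv | 3 equiv | 6 equiv | 3.00 equiv | 3.00 equiv (fed, over 8.0 h) | 3.00 equiv (fed, over 8.0 h) | 3.00 equiv | 3.00 equiv |
| second substrate | 1 equiv | 1 equiv | 1 equiv | 1 equiv | 1.00 equiv (fed, over 8.0 h) | 1.00 equiv | 1.00 equiv | 1.00 equiv (in portions, 4, over 8.0 h) | 1.00 equiv |
| protic impurity | 2 mM | 2 mM | 2 mM | 2 mM | 2.00 mM | 2.00 mM | 2.00 mM | 2.00 mM | 2.00 mM |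
| temperature | −15 °C | 0 °C | −15 °C | 0 °C | 0 °C | 0 °C |  | 0 °C |  |
| remark | run made earlier | run made earlier | run made earlier | run made earlier | all else is in the flask from the start; the feed brings no volume worth counting | all else is in the flask from the start; the feed brings no volume worth counting | the addition at −40 °C, then warmed to 0 °C; the feed brings no volume worth counting | first portion at the start, last at 8.0 h | everything together at the start at −40 °C, warmed to 0 °C at 8.0 h |
| time |  |  |  |  | 12 h | 12 h | 12 h | 12 h | 12 h |

- south (time / h: cross product / %, target / %, starting material / %): 3.00: 1, 11, 40; 6.00: 2, 17, 27; 8.00: 1, 16, 25; 12.0: 4, 23, 19; 15.0: 5, 29, 22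
- east (time / h: cross product / %, target / %, starting material / %): 1.00: 3, 8, 51; 2.00: 1, 11, 49; 3.00: 4, 17, 50; 6.00: 5, 26, 43; 12.0: 0, 44, 31
- south-west (time / h: cross product / %, target / %, starting material / %): 2.00: 3, 7, 52; 4.00: 0, 14, 38; 6.00: 0, 11, 28; 12.0: 3, 17, 25; 25.0: 1, 28, 21
- west (time / h: cross product / %, target / %, starting material / %): 2.50: 0, 47, 30; 5.00: 4, 74, 16; 8.00: 0, 83, 9; 10.0: 0, 91, 5; 12.0: 1, 97, 1

(standard deviation of a reading: 2 percentage points)

* the flask that comes out highest in amount of cross product, in percent of the starting material charged, or "all alike" when all lie within 1.5 percentage points (teal / blue / violet / grey / red / all alike)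
* cross product at the end, in percent of the starting material charged, teal
* cross product at the end, in percent of the starting material charged, blue
* cross product at the end, in percent of the starting material charged, violet
* cross product at the end, in percent of the starting material charged, grey
* cross product at the end, in percent of the starting material charged, red



- I take target and cross product as two steps of the same starting material, so its concentration cancels in the ratio of their rates, and that ratio is set by c(second substrate)/c(partner).
- Summed over the east run, cross product over target reads 0.123, with a scatter of 2 percentage points on each reading, and the charge there holds 3 equiv of partner against 1 equiv of second substrate.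
- That gives 0.368, my apparent selectivity factor s, which is cross product over target per unit of charged second substrate over charged partner; it is a reading of the east run and not the ratio of the two rates at equal concentrations, and these readings don't tell me whether c(second substrate)/c(partner) held its charge value through that run.
- In blue, c(partner) climbs from zero, and the feed has delivered as much partner as second substrate was charged after 2.67 h, so I put the early ratio above the charge ratio of the east run.
- In teal, the second substrate trickles into partner charged at 60.0 mM, so I put teal's ratio below that charge ratio.
- My own rough estimate for blue, which carries the east run's ratio over unchanged and takes target near the 44% that the east run shows at 12.0 h, is 5.40% of cross product, and it rests on cross-product readings that stand close to their scatter of 2 points.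
- The forecast also names blue, at 5.5% (range 2.5% to 12%), on the ground that “Slow partner feed keeps the pool alive longest alongside full substrate”. It gives teal 2.3%, violet 2.3%, grey 2.4% and red 2.2%.

Blue gives 8.24% of cross product, more than teal 1.18%, violet 1.96%, grey 1.24% or red 1.87%, and each lies inside its forecast range.

    second substrate + partner → second product (k = 0.00822 M⁻¹ s⁻¹, Ea = 68.0 kJ mol⁻¹)
    partner + protic impurity → quenched reagent (k = 0.0714 M⁻¹ s⁻¹, Ea = 58.0 kJ mol⁻¹)
    starting material + partner → target (k = 0.00132 M⁻¹ s⁻¹, Ea = 52.0 kJ mol⁻¹)
    starting material + second substrate → cross product (k = 6.02 × 10⁻⁴ M⁻¹ s⁻¹, Ea = 65.0 kJ mol⁻¹)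
    starting material ⇌ dormant form (K = 0.670, k = 9.64 × 10⁻⁴ s⁻¹, Ea = 92.0 kJ mol⁻¹, ΔH = −45.0 kJ mol⁻¹)
    (constants at 0 °C)

At 3.28 h in blue, second substrate goes 16 times as fast into second product as into cross product. Dividing blue's cross product by its target of 47.4% and then by s gives 0.472, a figure on the scale of the east run, whose charge ratio stands at 0.333 on that scale. The same division for teal, with 1.18% of cross product over 70.9% of target, gives 0.0452.

The numbers in the tables come from a simulation for substances that don't exist; scatter was added.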